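## Retrosynthetic overview

1. Target 27 ⇐ enone 26 by C9 ketone reduction; 26 ⇐ cyclohexanone 24 by a one-pot four-atom ring expansion (alkenyl addition to C9=O closes a transient ring B, then Grob cleavage of C4–C9 with loss of C5–Br; 6 → 10).
2. 24 ⇐ hydroxy ketone 19 + epoxy acid 23 (from angelic acid: LiAlH4, Sharpless epoxidation, RuO4).
3. 19 ⇐ 17 (Rubottom, C8–O) ⇐ 16 (bromolactonisation: lactone O–C6 and C5–Br) ⇐ 11 (amino-ester Ireland–Claisen: C7–C11 and the exo-methylene).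
4. 11 ⇐ 8 ⇐ 6 ⇐ prochiral dione 5 by desymmetrising transfer hydrogenation (sets C4/C5; all later centres are relayed from them).
5. 5 ⇐ cyclohexane-1,3-dione + MeI + acrolein + iodo-Wittig. Ring order: cyclohexanone (ring A) → γ-lactone → transient cyclohexene (ring B) → ten-membered ring.

Assumption: the target is taken exactly as drawn (cis-fused 6,12-lactone, 1(10)Z,4E); atoms are referred to by germacrane numbering C1–C15.
Assumption: Ru–(R,R)-TsDPEN gives the (3R) carbinol in step 4 and (R)-Me-CBS the (9R) carbinol in step 15 (quaternary side and alkenyl arm as the large groups); if a sense is reversed, the catalyst antipode is used.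

## Route

Step 1
Reactants: 1 cyclohexane-1,3-dione
Product: 2 2-methylcyclohexane-1,3-dione
Conditions: MeI, KOH, H2O–MeOH, 65 °C
Reagents that add atoms: iodomethane, CI
Why: C-alkylation of the stabilised 1,3-dione enolate (classical 2-methylation of dihydroresorcinol); no stereocentre.

Step 2
Reactants: 2 2-methylcyclohexane-1,3-dione; 3 acrolein
Product: 4 3-(1-methyl-2,6-dioxocyclohexyl)propanal
Conditions: H2O, 25 °C
Reagents that add atoms: none
Why: Michael addition of the acidic dione to acrolein builds quaternary C4 with the C3–C2–C1 chain; the product is still achiral.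

Step 3
Reactants: 4 3-(1-methyl-2,6-dioxocyclohexyl)propanal
Product: 5 2-[(3Z)-4-iodopent-3-en-1-yl]-2-methylcyclohexane-1,3-dione
Conditions: EtPPh3I, n-BuLi, THF, −78 °C; I2; NaHMDS, −20 °C; then 4, −78 → −20 °C
Reagents that add atoms: ethyltriphenylphosphonium iodide, CC[P+](c1ccccc1)(c1ccccc1)c1ccccc1.[I-]; iodine, II
Why: Stork–Zhao–Wittig olefination is aldehyde-selective at −78 °C and gives the (Z)-2-iodoalkene, which fixes the later Z-C1=C10 geometry.

Step 4
Reactants: 5 2-[(3Z)-4-iodopent-3-en-1-yl]-2-methylcyclohexane-1,3-dione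
Product: 6 (2R,3R)-3-hydroxy-2-[(3Z)-4-iodopent-3-en-1-yl]-2-methylcyclohexan-1-one
Conditions: RuCl(p-cymene)[(R,R)-TsDPEN] (1 mol %), HCO2H–Et3N 5:2, CH2Cl2, 25 °C
Reagents that add atoms: none
Why: Noyori asymmetric transfer hydrogenation desymmetrises the 2,2-disubstituted 1,3-dione; the catalyst selects one enantiotopic C=O and hydride enters anti to the larger chain, so C5–OH is cis to the chain and C4 becomes a defined quaternary centre.

Step 5
Reactants: 6 (2R,3R)-3-hydroxy-2-[(3Z)-4-iodopent-3-en-1-yl]-2-methylcyclohexan-1-one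
Product: 8 (5R,6R)-5-hydroxy-6-[(3Z)-4-iodopent-3-en-1-yl]-6-methylcyclohex-2-en-1-one, via selenide 7 (not isolated)
Conditions: LDA (2.3 equiv), THF, −78 °C; PhSeBr; then 30% H2O2, pyridine, CH2Cl2, 0 → 25 °C
Reagents that add atoms: benzeneselenenyl bromide, Br[Se]c1ccccc1
Why: Reich–Sharpless α-selenenylation and selenoxide syn-elimination; only C8 is enolisable (C4 is quaternary), so the C7=C8 enone forms regiospecifically and no stereocentre is touched.

Step 6
Reactants: 8 (5R,6R)-5-hydroxy-6-[(3Z)-4-iodopent-3-en-1-yl]-6-methylcyclohex-2-en-1-one; 9 acryloyl chloride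
Product: 11 (1R,6R)-6-[(3Z)-4-iodopent-3-en-1-yl]-6-methyl-5-oxocyclohex-3-en-1-yl 3-(pyrrolidin-1-yl)propanoate, via acrylate 10 (not isolated)
Conditions: 9, Et3N, CH2Cl2, −20 °C; then pyrrolidine, 0 °C
Reagents that add atoms: pyrrolidine, C1CCNC1
Why: O-acylation followed by aza-Michael addition gives Still's β-aminopropionate ester, a masked acrylate for the Claisen step.

Step 7
Reactants: 11 (1R,6R)-6-[(3Z)-4-iodopent-3-en-1-yl]-6-methyl-5-oxocyclohex-3-en-1-yl 3-(pyrrolidin-1-yl)propanoate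
Product: 16 2-[(1R,4R)-4-[(3Z)-4-iodopent-3-en-1-yl]-4-methyl-5-oxocyclohex-2-en-1-yl]prop-2-enoic acid, via bis-silyl ketene acetal 12 (not isolated), via rearranged silyl ester 13 (not isolated), via keto amino acid 14 (not isolated), via methylammonium iodide 15 (not isolated)
Conditions: LDA (2.5 equiv) added to 11 + Me3SiCl/Et3N, THF, −78 °C, then 60 °C; MeOH, 25 °C; MeI; aq NaHCO3, 40 °C; H3O+
Reagents that add atoms: chlorotrimethylsilane, C[Si](C)(C)Cl; iodomethane, CI
Why: Ireland–Claisen rearrangement in Still's α-methylene-acid format: in-situ silylation turns the α′-blocked enone into its 2-silyloxydiene (γ-deprotonation), exposing the C5–O/C6=C7 allyl ester, and the suprafacial [3,3] shift forms C7–C11 on the face of the departing C5–O (cis to the chain); N-methylation and elimination of the Mannich base then give the acrylic acid.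

Step 8
Reactants: 16 2-[(1R,4R)-4-[(3Z)-4-iodopent-3-en-1-yl]-4-methyl-5-oxocyclohex-2-en-1-yl]prop-2-enoic acid
Product: 17 (3aS,6S,7R,7aR)-7-bromo-6-[(3Z)-4-iodopent-3-en-1-yl]-6-methyl-3-methylidenehexahydro-1-benzofuran-2,5-dione
Conditions: NBS, NaHCO3 (cat.), THF–H2O, 0 °C
Reagents that add atoms: N-bromosuccinimide, O=C1CCC(=O)N1Br
Why: Bromolactonisation (5-exo, anti addition): the carboxylate attacks C6 on the face of the C7 side chain to give the cis-fused α-methylene lactone, and bromine ends up at C5 on the opposite face, trans to the C4 chain as the later fragmentation requires.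

Step 9
Reactants: 17 (3aS,6S,7R,7aR)-7-bromo-6-[(3Z)-4-iodopent-3-en-1-yl]-6-methyl-3-methylidenehexahydro-1-benzofuran-2,5-dione
Product: 19 (3aR,4R,6S,7R,7aR)-7-bromo-4-hydroxy-6-[(3Z)-4-iodopent-3-en-1-yl]-6-methyl-3-methylidenehexahydro-1-benzofuran-2,5-dione, via silyl enol ether 18 (not isolated)
Conditions: Me3SiOTf, Et3N, CH2Cl2, −78 → 0 °C; DMDO, acetone, −40 °C; aq citric acid
Reagents that add atoms: trimethylsilyl trifluoromethanesulfonate, C[Si](C)(C)OS(=O)(=O)C(F)(F)F; dimethyldioxirane, CC1(C)OO1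
Why: Rubottom oxidation under base-free soft enolisation (only C8 can enolise); DMDO attacks the enol ether anti to the C7–C11 bond of the cis-fused lactone, so C8–OH is trans to C7–C11.

Step 10
Reactants: 20 angelic acid
Product: 21 (2Z)-2-methylbut-2-en-1-ol
Conditions: LiAlH4, Et2O, 0 °C
Reagents that add atoms: none
Why: Hydride reduction of the unsaturated acid to the allylic alcohol with retention of the Z geometry.

Step 11
Reactants: 21 (2Z)-2-methylbut-2-en-1-ol
Product: 22 [(2R,3S)-2,3-dimethyloxiran-2-yl]methanol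
Conditions: Ti(OiPr)4, D-(−)-DET, t-BuOOH, 4 Å MS, CH2Cl2, −20 °C
Reagents that add atoms: tert-butyl hydroperoxide, CC(C)(C)OO
Why: Sharpless asymmetric epoxidation; D-(−)-tartrate delivers oxygen to the upper face of the allylic alcohol (mnemonic orientation), giving the (2R,3S) cis-epoxide.

Step 12
Reactants: 22 [(2R,3S)-2,3-dimethyloxiran-2-yl]methanol
Product: 23 (2S,3S)-2,3-dimethyloxirane-2-carboxylic acid
Conditions: RuCl3 (2 mol %), NaIO4, MeCN–CCl4–H2O, 0 → 25 °C
Reagents that add atoms: sodium periodate, [Na+].[O-]I(=O)(=O)=O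
Why: Sharpless RuO4 oxidation of the primary alcohol to the acid leaves the epoxide and both centres intact (the C2 descriptor changes only through CIP priorities).

Step 13
Reactants: 19 (3aR,4R,6S,7R,7aR)-7-bromo-4-hydroxy-6-[(3Z)-4-iodopent-3-en-1-yl]-6-methyl-3-methylidenehexahydro-1-benzofuran-2,5-dione; 23 (2S,3S)-2,3-dimethyloxirane-2-carboxylic acid
Product: 24 (3aR,4R,6S,7R,7aR)-7-bromo-6-[(3Z)-4-iodopent-3-en-1-yl]-6-methyl-3-methylidene-2,5-dioxooctahydro-1-benzofuran-4-yl (2S,3S)-2,3-dimethyloxirane-2-carboxylate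
Conditions: DCC, DMAP (0.1 equiv), CH2Cl2, 0 °C
Reagents that add atoms: none
Why: Steglich esterification of the only free hydroxyl; low temperature and little DMAP limit epimerisation of the α-acyloxy ketone centre C8.

Step 14
Reactants: 24 (3aR,4R,6S,7R,7aR)-7-bromo-6-[(3Z)-4-iodopent-3-en-1-yl]-6-methyl-3-methylidene-2,5-dioxooctahydro-1-benzofuran-4-yl (2S,3S)-2,3-dimethyloxirane-2-carboxylate
Product: 26 (3aS,4R,6Z,10E,11aS)-6,10-dimethyl-3-methylidene-2,5-dioxo-2,3,3a,4,5,8,9,11a-octahydrocyclodeca[b]furan-4-yl (2S,3S)-2,3-dimethyloxirane-2-carboxylate, via bicyclic silyl ether 25 (not isolated)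
Conditions: CrCl2 (15 mol %), NiCl2 (3 mol %), Mn (2 equiv), Me3SiCl (2.2 equiv), THF–DMF 10:1, 25 °C; then CsF (8 equiv), 0 °C, 30 min; pH 7 buffer
Reagents that add atoms: chlorotrimethylsilane, C[Si](C)(C)Cl
Why: Proposed new method: a Ni/Cr-catalysed (Mn/Me3SiCl turnover) intramolecular alkenylation of the C9 ketone closes ring B as silyl ether 25, and fluoride then frees the tertiary caesium alkoxide, whose C4–C9 bond lies anti-periplanar to the equatorial C5–Br, so a Grob fragmentation expels bromide and inserts the four-carbon alkenyl chain into the ring (6 → 10) with E-C4=C5 from the trans Br/chain relationship and Z-C1=C10 from the vinyl iodide; the closest known reactions are the SmI2 Barbier-cyclisation/Grob-fragmentation sequence of iodoalkyl keto mesylates and fluoride-triggered Grob fragmentations of silyl ethers, whereas an alkenyl-chromium-initiated version with a halide nucleofuge has not been shown.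

Step 15
Reactants: 26 (3aS,4R,6Z,10E,11aS)-6,10-dimethyl-3-methylidene-2,5-dioxo-2,3,3a,4,5,8,9,11a-octahydrocyclodeca[b]furan-4-yl (2S,3S)-2,3-dimethyloxirane-2-carboxylate
Product: 27 (3aS,4R,5R,6Z,10E,11aS)-5-hydroxy-6,10-dimethyl-3-methylidene-2-oxo-2,3,3a,4,5,8,9,11a-octahydrocyclodeca[b]furan-4-yl (2S,3S)-2,3-dimethyloxirane-2-carboxylate
Conditions: (R)-Me-CBS (0.5 equiv), catecholborane (1.5 equiv), toluene, −78 °C
Reagents that add atoms: none
Why: Corey–Bakshi–Shibata reduction gives reagent-controlled 1,2-reduction of the enone carbonyl to the (9R) carbinol and leaves the α-methylene lactone, the epoxy ester and both ring alkenes untouched at −78 °C.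

## Compound list

1 | cyclohexane-1,3-dione | O=C1CCCC(=O)C1 | starting material
2 | 2-methylcyclohexane-1,3-dione | CC1C(=O)CCCC1=O | intermediate
3 | acrolein | C=CC=O | starting material
4 | 3-(1-methyl-2,6-dioxocyclohexyl)propanal | CC1(CCC=O)C(=O)CCCC1=O | intermediate
5 | 2-[(3Z)-4-iodopent-3-en-1-yl]-2-methylcyclohexane-1,3-dione | CC1(CC/C=C(/C)I)C(=O)CCCC1=O | intermediate
6 | (2R,3R)-3-hydroxy-2-[(3Z)-4-iodopent-3-en-1-yl]-2-methylcyclohexan-1-one (OH cis to the chain) | O=C1[C@](C)(CC/C=C(/C)I)[C@H](O)CCC1 | intermediate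
7 | 6-(phenylselanyl) derivative of 6 (epimers at the selenium-bearing carbon) | O=C1[C@](C)(CC/C=C(/C)I)[C@H](O)CCC1[Se]c1ccccc1 | intermediate (not isolated)
8 | (5R,6R)-5-hydroxy-6-[(3Z)-4-iodopent-3-en-1-yl]-6-methylcyclohex-2-en-1-one | O=C1[C@](C)(CC/C=C(/C)I)[C@H](O)CC=C1 | intermediate
9 | acryloyl chloride | C=CC(=O)Cl | starting material
10 | (1R,6R)-6-[(3Z)-4-iodopent-3-en-1-yl]-6-methyl-5-oxocyclohex-3-en-1-yl prop-2-enoate | O=C1[C@](C)(CC/C=C(/C)I)[C@H](OC(=O)C=C)CC=C1 | intermediate (not isolated)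
11 | (1R,6R)-6-[(3Z)-4-iodopent-3-en-1-yl]-6-methyl-5-oxocyclohex-3-en-1-yl 3-(pyrrolidin-1-yl)propanoate | O=C1[C@](C)(CC/C=C(/C)I)[C@H](OC(=O)CCN2CCCC2)CC=C1 | intermediate
12 | trimethylsilyl ketene acetal of 11 with the enone as its 2-(trimethylsilyloxy)-1,3-diene (C9-OSi, C8=C9, C6=C7) | C[Si](C)(C)OC=1[C@](C)(CC/C=C(/C)I)[C@H](OC(O[Si](C)(C)C)=CCN2CCCC2)C=CC=1 | intermediate (not isolated)
13 | Claisen product of 12: trimethylsilyl ester with C7–C11 bond on the former C5–O face, C5=C6, C8=C9 silyl enol ether (C11 epimers) | C[Si](C)(C)OC=1[C@](C)(CC/C=C(/C)I)C=C[C@H](C(CN2CCCC2)C(=O)O[Si](C)(C)C)C=1 | intermediate (not isolated)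
14 | 2-[(1R,4R)-4-[(3Z)-4-iodopent-3-en-1-yl]-4-methyl-5-oxocyclohex-2-en-1-yl]-3-(pyrrolidin-1-yl)propanoic acid (C2 epimers) | O=C1[C@](C)(CC/C=C(/C)I)C=C[C@H](C(CN2CCCC2)C(=O)O)C1 | intermediate (not isolated)
15 | N-methylpyrrolidinium iodide of 14 | O=C1[C@](C)(CC/C=C(/C)I)C=C[C@H](C(C[N+]2(C)CCCC2)C(=O)O)C1.[I-] | intermediate (not isolated)
16 | 2-[(1R,4R)-4-[(3Z)-4-iodopent-3-en-1-yl]-4-methyl-5-oxocyclohex-2-en-1-yl]prop-2-enoic acid | O=C1[C@](C)(CC/C=C(/C)I)C=C[C@H](C(=C)C(=O)O)C1 | intermediate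
17 | (3aS,6S,7R,7aR)-7-bromo-6-[(3Z)-4-iodopent-3-en-1-yl]-6-methyl-3-methylidenehexahydro-1-benzofuran-2,5-dione (cis-fused lactone; Br trans to lactone O and to the chain) | O=C1[C@](C)(CC/C=C(/C)I)[C@@H](Br)[C@@H]2OC(=O)C(=C)[C@@H]2C1 | intermediate
18 | 5-(trimethylsilyloxy) enol ether of 17 (C8=C9) | C[Si](C)(C)OC=1[C@](C)(CC/C=C(/C)I)[C@@H](Br)[C@@H]2OC(=O)C(=C)[C@@H]2C=1 | intermediate (not isolated)
19 | (3aR,4R,6S,7R,7aR)-7-bromo-4-hydroxy-6-[(3Z)-4-iodopent-3-en-1-yl]-6-methyl-3-methylidenehexahydro-1-benzofuran-2,5-dione | O=C1[C@](C)(CC/C=C(/C)I)[C@@H](Br)[C@@H]2OC(=O)C(=C)[C@@H]2[C@H]1O | intermediate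
20 | angelic acid, (2Z)-2-methylbut-2-enoic acid | C/C=C(/C)C(=O)O | starting material
21 | (2Z)-2-methylbut-2-en-1-ol | C/C=C(/C)CO | intermediate
22 | [(2R,3S)-2,3-dimethyloxiran-2-yl]methanol | OC[C@@]1(C)O[C@H]1C | intermediate
23 | (2S,3S)-2,3-dimethyloxirane-2-carboxylic acid | OC(=O)[C@@]1(C)O[C@H]1C | intermediate
24 | (3aR,4R,6S,7R,7aR)-7-bromo-6-[(3Z)-4-iodopent-3-en-1-yl]-6-methyl-3-methylidene-2,5-dioxooctahydro-1-benzofuran-4-yl (2S,3S)-2,3-dimethyloxirane-2-carboxylate | O=C1[C@](C)(CC/C=C(/C)I)[C@@H](Br)[C@@H]2OC(=O)C(=C)[C@@H]2[C@H]1OC(=O)[C@@]3(C)O[C@H]3C | intermediate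
25 | 9-bromo-5,8a-dimethyl-3-methylidene-2-oxo-4a-(trimethylsilyloxy)-2,3,3a,4,4a,7,8,8a,9,9a-decahydronaphtho[2,3-b]furan-4-yl (2S,3S)-2,3-dimethyloxirane-2-carboxylate (4a-OSi cis to 8a-Me expected; other centres as in 24) | CC1=CCC[C@]2(C)[C@@H](Br)[C@@H]3OC(=O)C(=C)[C@@H]3[C@@H](OC(=O)[C@@]4(C)O[C@H]4C)[C@]12O[Si](C)(C)C | intermediate (not isolated)
26 | (3aS,4R,6Z,10E,11aS)-6,10-dimethyl-3-methylidene-2,5-dioxo-2,3,3a,4,5,8,9,11a-octahydrocyclodeca[b]furan-4-yl (2S,3S)-2,3-dimethyloxirane-2-carboxylate | C=C1C(=O)O[C@H]2/C=C(\C)CC/C=C(/C)C(=O)[C@H](OC(=O)[C@@]3(C)O[C@H]3C)[C@@H]12 | intermediate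
27 | (3aS,4R,5R,6Z,10E,11aS)-5-hydroxy-6,10-dimethyl-3-methylidene-2-oxo-2,3,3a,4,5,8,9,11a-octahydrocyclodeca[b]furan-4-yl (2S,3S)-2,3-dimethyloxirane-2-carboxylate | C=C1C(=O)O[C@H]2/C=C(\C)CC/C=C(/C)[C@@H](O)[C@H](OC(=O)[C@@]3(C)O[C@H]3C)[C@@H]12 | target

## Step count and risks

Total steps: 15. Longest linear sequence: 12 (steps 1–9 and 13–15); steps 10–12 make the side-chain acid.

Steps most likely to fail:

- **Step 7 (Claisen on an enone-containing ester).** The dienolate could expel the C5 carboxylate before it is silylated. The fallback sets out from 11: the ketone is first masked as the isolable tert-butyldimethylsilyl dienol ether F1 (TBSOTf, Et3N, CH2Cl2, −78 °C). F1 then has a single enolisable site and undergoes an ordinary Ireland–Claisen rearrangement (LDA 1.2 equiv, Me3SiCl, THF, −78 → 60 °C) through its trimethylsilyl ketene acetal F2 to the rearranged silyl ester F3. 1 M HCl removes both silyl groups, and the sequence comes back to the route at 14, which is methylated and eliminated to 16 as in step 7.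

- **Step 14 (proposed new cascade).** Risks are opening of the epoxy ester by Me3SiCl, reduction of the α-acyloxy ketone by Cr(II), and acyl migration or C8 epimerisation during the fluoride stage. The fallback uses known chemistry and sets out from 24: a stoichiometric Nozaki–Hiyama–Kishi cyclisation (CrCl2 4 equiv, NiCl2 1 mol %, DMSO, 25 °C, aqueous work-up) isolates the bicyclic bromo alcohol F4. F4 is then fragmented in a separate classical alkoxide Wharton–Grob step (KHMDS, 18-crown-6, THF, −78 → 0 °C), which comes back to the route at 26.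

- **Step 15 (C9 configuration).** The macrocycle may override the CBS reagent, or the branched C8 arm may act as the large group. The fallback sets out from 26: Luche reduction (NaBH4, CeCl3, MeOH, −78 °C) under substrate control. If this gives the 9-epimeric alcohol F5, Mitsunobu inversion with formic acid (PPh3, DIAD, THF, 0 °C) gives the inverted formate F6, and mild formate cleavage (KHCO3, MeOH–H2O, 0 °C) comes back to the route at 27.

## Further compounds

F1 | step 7 | (1R,6R)-5-(tert-butyldimethylsilyloxy)-6-[(3Z)-4-iodopent-3-en-1-yl]-6-methylcyclohexa-2,4-dien-1-yl 3-(pyrrolidin-1-yl)propanoate | CC(C)(C)[Si](C)(C)OC=1[C@](C)(CC/C=C(/C)I)[C@H](OC(=O)CCN2CCCC2)C=CC=1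
F2 | step 7 | trimethylsilyl ketene acetal of F1 | CC(C)(C)[Si](C)(C)OC=1[C@](C)(CC/C=C(/C)I)[C@H](OC(O[Si](C)(C)C)=CCN2CCCC2)C=CC=1
F3 | step 7 | Claisen product of F2: trimethylsilyl ester with C7–C11 bond on the former C5–O face, C5=C6, C8=C9 tert-butyldimethylsilyl enol ether | CC(C)(C)[Si](C)(C)OC=1[C@](C)(CC/C=C(/C)I)C=C[C@H](C(CN2CCCC2)C(=O)O[Si](C)(C)C)C=1
F4 | step 14 | 9-bromo-4a-hydroxy-5,8a-dimethyl-3-methylidene-2-oxo-2,3,3a,4,4a,7,8,8a,9,9a-decahydronaphtho[2,3-b]furan-4-yl (2S,3S)-2,3-dimethyloxirane-2-carboxylate (4a-OH cis to 8a-Me; other centres as in 24) | CC1=CCC[C@]2(C)[C@@H](Br)[C@@H]3OC(=O)C(=C)[C@@H]3[C@@H](OC(=O)[C@@]4(C)O[C@H]4C)[C@]12O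
F5 | step 15 | (3aS,4R,5S,6Z,10E,11aS)-5-hydroxy-6,10-dimethyl-3-methylidene-2-oxo-2,3,3a,4,5,8,9,11a-octahydrocyclodeca[b]furan-4-yl (2S,3S)-2,3-dimethyloxirane-2-carboxylate (9-epimer of 27) | C=C1C(=O)O[C@H]2/C=C(\C)CC/C=C(/C)[C@H](O)[C@H](OC(=O)[C@@]3(C)O[C@H]3C)[C@@H]12
F6 | step 15 | (3aS,4R,5R,6Z,10E,11aS)-5-(formyloxy)-6,10-dimethyl-3-methylidene-2-oxo-2,3,3a,4,5,8,9,11a-octahydrocyclodeca[b]furan-4-yl (2S,3S)-2,3-dimethyloxirane-2-carboxylate | C=C1C(=O)O[C@H]2/C=C(\C)CC/C=C(/C)[C@@H](OC=O)[C@H](OC(=O)[C@@]3(C)O[C@H]3C)[C@@H]12
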